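6.35 s was the number I carried: the partner's life, the time in which the coupling partner falls to 36.8% of its strength, taking the decline as exponential. I read it from the autumn run. The logarithm of the fraction of starting material left counts the partner it has met, and at 10.0 s that count stood at 79.3% of its plateau value.

| flask | starting material | coupling partner | second substrate | third substrate | protic impurity | remark | time |
|---|---|---|---|---|---|---|---|
| autumn | 32 mM | 96 mM | 32 mM | 32 mM | 9.6 mM | run made earlier |  |
| spring | 32 mM | 48 mM | 32 mM | 32 mM | 9.6 mM | run made earlier |  |
| midnight | 32 mM | 72 mM | 32 mM | 32 mM | 9.6 mM | run made earlier |  |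
| red | 32 mM (fed, over 1.5 min) | 96.0 mM | 32.0 mM | 32.0 mM | 9.60 mM | all else is in the flask from the start; the feed brings no volume worth counting | 2.0 min |
| teal | 32 mM | 96.0 mM | 32.0 mM (fed, over 1.5 min) | 32.0 mM | 9.60 mM | all else is in the flask from the start; the feed brings no volume worth counting | 2.0 min |
| grey | 32 mM (in portions, 3, over 1.5 min) | 96.0 mM | 32.0 mM | 32.0 mM | 9.60 mM | first portion at the start, last at 1.5 min | 2.0 min |
| ochre | 32 mM | 96.0 mM | 32.0 mM | 32.0 mM | 9.60 mM | everything together at the start | 2.0 min |

- autumn (time / s: target / %, starting material / %): 10.0: 57.5, 46.1; 20.0: 60.3, 37.6; 30.0: 59.4, 37.7; 40.0: 61.6, 38.0; 50.0: 63.4, 37.3; 60.0: 61.6, 37.4; 80.0: 62.6, 38.0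
- spring (time / s: target / %, starting material / %): 10.0: 31.0, 69.5; 15.0: 32.5, 67.8; 20.0: 32.9, 66.0; 30.0: 33.7, 67.2; 50.0: 32.3, 68.2; 80.0: 31.8, 66.9; 120: 34.2, 67.2
- midnight (time / s: target / %, starting material / %): 15.0: 46.9, 52.9; 30.0: 47.9, 52.5; 50.0: 47.1, 53.4; 60.0: 45.9, 51.8; 80.0: 48.7, 51.8; 90.0: 45.9, 53.4; 120: 46.1, 51.3

(readings scatter by 1 percentage point)



- the flask with the highest amount of target, in percent of the starting material charged ("all alike" if they lie within 1.5 percentage points) (red / teal / grey / ochre / all alike)
- final target, as a percentage of the starting material charged, in red
- final target, as a percentage of the starting material charged, in teal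
- final target, as a percentage of the starting material charged, in grey
- final target, as a percentage of the starting material charged, in ochre

The plateau target rose from 33.7% with 48 mM of coupling partner to 62.6% with 96 mM, so I took the coupling partner as the limiting reagent. Then I set out the ladder, fastest first. One life was the bottom rung. The autumn plateau stood by 20.0 s, or 3.15 lives, and I expected ochre to repeat that run. Grey's portions came 45.0 s apart, or 7.09 lives, so I expected its first portion to meet the partner at full strength and the next to come late. The slow feeds ran 90 s, or 14.2 lives. In red, then, I reckoned the target as the share of feed entering during one life, 7.05%.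

The forecast gave red 9%, teal 85%, grey 24% and ochre 62%, with teal highest, and held that “withholding a competitor leaves surplus partner”. Its red stood above my share.

The flasks gave red 7.10%, teal 65.7%, grey 23.4% and ochre 62.3%, with teal highest.

    coupling partner + protic impurity → quenched reagent (k = 0.990 M⁻¹ s⁻¹)
    second substrate + coupling partner → second product (k = 0.560 M⁻¹ s⁻¹)
    starting material + coupling partner → target (k = 2.50 M⁻¹ s⁻¹)
    third substrate → decomposition product (k = 6.10 × 10⁻⁵ s⁻¹)
    coupling partner → decomposed reagent (k = 0.0990 s⁻¹)
    third substrate + coupling partner → third product (k = 5.40 M⁻¹ s⁻¹)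

Teal stood 19 percentage points below the forecast. In one life the teal feed let in 2.26 mM of second substrate, and second product ended at 0.452 mM against 6.28 mM in ochre, but decomposed reagent rose from 38.6 mM to 42.4 mM. The partner's own decay is the largest single effect on the gap between teal and red: without it the gap falls from 59 points to 19 points. Red gave 7.10% beside the share of 7.05%. The same flask as red with 240 mM of coupling partner stood above that share, at 19.1%.

Readings and results were computed from invented constants, and the scatter is random.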